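## Retrosynthetic overview

1. The target is taken from its roughly 1:1 spiro-epimer pair by acid equilibration and HPLC; the pair comes from hydrogenation of an alkene made by Julia–Kocienski olefination in the middle of the six-carbon linker (phthalide propanal + spiroketal tetrazolyl sulfone).
2. Phthalide fragment: the lactone ring is closed by Br/Li exchange, CO2 capture and lactonisation of an ortho-bromo benzylic alcohol; C3 comes from Noyori transfer hydrogenation of an aryl ketone (Weinreb amide + acetal Grignard reagent).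
3. Spiroketal fragment: both tetrahydrofuran rings close in one acid-mediated desilylation/spiroketalisation of a 1,7-bis(silyloxy)-4-ketone, made from a lithium acetylide and a Weinreb amide followed by alkyne hydrogenation.
4. C7'' comes from ketoreductase reduction of ethyl levulinate; C2'' from transfer hydrogenation of the TMS-ynone built from 4-chlorobutanoyl chloride and bis(trimethylsilyl)acetylene.
5. Ring order: phthalide lactone (fragment 1); separately the two spiroketal rings together (fragment 2); fragment union; spiro centre fixed last.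

Assumption: the target is the (3S,2''S,5''S,7''S) isomer read from the SMILES; a 2,7-dialkyl-1,6-dioxaspiro[4.4]nonane has no useful thermodynamic bias at the spiro carbon, so that centre is carried as a ca. 1:1 epimer pair (SMILES left open at that atom) and fixed by separation with acid recycling in the last step.

## Route

Step 1
Reactants: 1 3,5-dimethoxybenzoyl chloride
Product: 2 N,3,5-trimethoxy-N-methylbenzamide
Conditions: MeNH(OMe)·HCl (1.1 equiv), Et3N (2.3 equiv), CH2Cl2, 0 °C → rt
Reagents that add atoms: N,O-dimethylhydroxylamine hydrochloride, CNOC.Cl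
Why: N-acylation of the liberated amine by the acid chloride (Weinreb amide formation) is fast and clean, and no stereocentre is involved.

Step 2
Reactants: 2 N,3,5-trimethoxy-N-methylbenzamide; 3 [2-(1,3-dioxan-2-yl)ethyl]magnesium bromide (commercial THF solution)
Product: 5 3-(1,3-dioxan-2-yl)-1-(3,5-dimethoxyphenyl)propan-1-one, via magnesium chelate adduct 4 (not isolated)
Conditions: THF, 0 °C → rt; sat. aq NH4Cl
Reagents that add atoms: none
Why: Weinreb ketone synthesis, in which the N-methoxy magnesium chelate resists a second addition and collapses to the ketone only on quench, while the dioxane acetal is inert to the Grignard reagent.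

Step 3
Reactants: 5 3-(1,3-dioxan-2-yl)-1-(3,5-dimethoxyphenyl)propan-1-one
Product: 6 (1S)-3-(1,3-dioxan-2-yl)-1-(3,5-dimethoxyphenyl)propan-1-ol
Conditions: RuCl[(S,S)-TsDPEN](p-cymene) (1 mol %), HCO2H/Et3N (5:2), EtOAc, 30 °C
Reagents that add atoms: none
Why: Noyori asymmetric transfer hydrogenation, in which the (S,S)-TsDPEN ruthenium hydride delivers hydrogen to the ketone face that places the aryl group under the arene ligand, giving the (S)-benzylic alcohol (about 95% ee expected for aryl n-alkyl ketones) and so setting the future C3.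

Step 4
Reactants: 6 (1S)-3-(1,3-dioxan-2-yl)-1-(3,5-dimethoxyphenyl)propan-1-ol
Product: 7 (1S)-1-(2-bromo-3,5-dimethoxyphenyl)-3-(1,3-dioxan-2-yl)propan-1-ol
Conditions: NBS (1.02 equiv), MeCN, 0 °C, dark
Reagents that add atoms: N-bromosuccinimide, BrN1C(=O)CCC1=O
Why: Electrophilic aromatic bromination goes to the position ortho to the side chain (para to one OMe, ortho to the other) rather than the crowded position between the two OMe groups, as is usual for 3,5-dimethoxybenzyl systems, and the stereocentre is not touched.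

Step 5
Reactants: 7 (1S)-1-(2-bromo-3,5-dimethoxyphenyl)-3-(1,3-dioxan-2-yl)propan-1-ol
Product: 10 (3S)-3-[2-(1,3-dioxan-2-yl)ethyl]-5,7-dimethoxyisobenzofuran-1(3H)-one, via dilithiated aryl alkoxide 8 (not isolated), via hydroxy acid 9 (not isolated)
Conditions: n-BuLi (2.2 equiv), THF, −78 °C; CO2 (g), −78 → 0 °C; 1 M HCl to pH 2, EtOAc, rt
Reagents that add atoms: carbon dioxide, O=C=O
Why: Deprotonation of the alcohol and bromine–lithium exchange give an aryllithium that is carboxylated by CO2, and the resulting ortho-(hydroxyalkyl)benzoic acid lactonises spontaneously on acidification to the phthalide without breaking the C–O bond of the stereocentre, so (S) is retained.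

Step 6
Reactants: 10 (3S)-3-[2-(1,3-dioxan-2-yl)ethyl]-5,7-dimethoxyisobenzofuran-1(3H)-one
Product: 11 (3S)-5,7-dimethoxy-3-(3-oxopropyl)isobenzofuran-1(3H)-one
Conditions: 2 M aq HCl, THF, 45 °C
Reagents that add atoms: water, O
Why: Acid-catalysed acetal hydrolysis unmasks the aldehyde, while the phthalide C3–O bond does not ionise because both OMe groups are meta to the benzylic carbon and the ring carries the lactone carbonyl.

Step 7
Reactants: 12 ethyl levulinate (ethyl 4-oxopentanoate)
Product: 13 ethyl (4S)-4-hydroxypentanoate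
Conditions: ketoreductase (Prelog-selective NADH-dependent alcohol dehydrogenase), NAD+ (cat.), i-PrOH (15% v/v), phosphate buffer pH 7.0, 30 °C; MTBE extraction without acid or heat
Reagents that add atoms: none
Why: Enzymatic asymmetric ketone reduction by a ketoreductase delivers hydride from NADH to the Re face of the methyl ketone (Prelog rule), giving the (S)-alcohol in >99% ee as the future C7'', with isopropanol recycling the cofactor.

Step 8
Reactants: 13 ethyl (4S)-4-hydroxypentanoate
Product: 14 ethyl (4S)-4-[(tert-butyldimethylsilyl)oxy]pentanoate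
Conditions: TBSCl (1.2 equiv), imidazole (2.5 equiv), DMF, rt
Reagents that add atoms: tert-butyldimethylsilyl chloride, CC(C)(C)[Si](C)(C)Cl
Why: Standard O-silylation of the secondary alcohol blocks lactonisation to valerolactone and does not touch the stereocentre.

Step 9
Reactants: 14 ethyl (4S)-4-[(tert-butyldimethylsilyl)oxy]pentanoate
Product: 15 (4S)-4-[(tert-butyldimethylsilyl)oxy]-N-methoxy-N-methylpentanamide
Conditions: MeNH(OMe)·HCl (1.5 equiv), i-PrMgCl (3.0 equiv), THF, −20 → 0 °C; sat. aq NH4Cl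
Reagents that add atoms: N,O-dimethylhydroxylamine hydrochloride, CNOC.Cl
Why: Direct ester aminolysis by the magnesium amide generated in the flask gives the Weinreb amide, and the silyloxy stereocentre, remote from the carbonyl, is unaffected.

Step 10
Reactants: 16 4-chlorobutanoyl chloride; 17 bis(trimethylsilyl)acetylene
Product: 18 6-chloro-1-(trimethylsilyl)hex-1-yn-3-one
Conditions: AlCl3 (1.1 equiv), CH2Cl2, 0 °C
Reagents that add atoms: none
Why: Friedel–Crafts-type acylative desilylation of the bis-silyl alkyne stops after one acylation because the ynone product is deactivated.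

Step 11
Reactants: 18 6-chloro-1-(trimethylsilyl)hex-1-yn-3-one
Product: 19 (3S)-6-chloro-1-(trimethylsilyl)hex-1-yn-3-ol
Conditions: Ru[(S,S)-TsDPEN](p-cymene) (preformed amido complex, 1 mol %), i-PrOH, rt
Reagents that add atoms: none
Why: Noyori asymmetric transfer hydrogenation of an alkynyl ketone, in which the alkyne takes the role of the π-substituent, so the (S,S) catalyst gives the (S)-propargylic alcohol (typically ≥97% ee), the future C2''.

Step 12
Reactants: 19 (3S)-6-chloro-1-(trimethylsilyl)hex-1-yn-3-ol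
Product: 20 tert-butyl{[(3S)-6-chloro-1-(trimethylsilyl)hex-1-yn-3-yl]oxy}dimethylsilane
Conditions: TBSCl (1.2 equiv), imidazole (2.5 equiv), DMF, rt
Reagents that add atoms: tert-butyldimethylsilyl chloride, CC(C)(C)[Si](C)(C)Cl
Why: Standard O-silylation of the propargylic alcohol proceeds with retention because the C–O bond is not broken.

Step 13
Reactants: 20 tert-butyl{[(3S)-6-chloro-1-(trimethylsilyl)hex-1-yn-3-yl]oxy}dimethylsilane
Product: 21 tert-butyl{[(3S)-6-chlorohex-1-yn-3-yl]oxy}dimethylsilane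
Conditions: K2CO3 (0.2 equiv), MeOH, rt
Reagents that add atoms: none
Why: Base-catalysed methanolysis cleaves only the alkynyl C–Si bond (protodesilylation), leaving the O-TBS ether and the primary chloride intact.

Step 14
Reactants: 21 tert-butyl{[(3S)-6-chlorohex-1-yn-3-yl]oxy}dimethylsilane; 15 (4S)-4-[(tert-butyldimethylsilyl)oxy]-N-methoxy-N-methylpentanamide
Product: 24 (2S,8S)-2,8-bis[(tert-butyldimethylsilyl)oxy]-11-chloroundec-6-yn-5-one, via lithium acetylide 22 (not isolated), via lithium hemiaminal adduct 23 (not isolated)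
Conditions: n-BuLi (1.05 equiv), THF, −78 °C; then 15, −78 → 0 °C; sat. aq NH4Cl
Reagents that add atoms: none
Why: Acylation of the lithium acetylide by the Weinreb amide stops at the stable chelate (Weinreb ketone synthesis), the alkyl chloride is inert at these temperatures, and neither stereocentre is touched.

Step 15
Reactants: 24 (2S,8S)-2,8-bis[(tert-butyldimethylsilyl)oxy]-11-chloroundec-6-yn-5-one
Product: 25 (2S,8R)-2,8-bis[(tert-butyldimethylsilyl)oxy]-11-chloroundecan-5-one
Conditions: H2 (1 atm), 10% Pd/C, EtOAc, rt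
Reagents that add atoms: none
Why: Heterogeneous catalytic hydrogenation reduces the conjugated alkyne fully to CH2CH2 while the ketone, silyl ethers and primary chloride survive; the C8 descriptor changes to R only because the CIP priorities change.

Step 16
Reactants: 25 (2S,8R)-2,8-bis[(tert-butyldimethylsilyl)oxy]-11-chloroundecan-5-one
Product: 26 (2S,8R)-2,8-bis[(tert-butyldimethylsilyl)oxy]-11-[(1-phenyl-1H-tetrazol-5-yl)sulfanyl]undecan-5-one
Conditions: 1-phenyl-1H-tetrazole-5-thiol (1.2 equiv), K2CO3 (1.5 equiv), DMF, 60 °C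
Reagents that add atoms: 1-phenyl-1H-tetrazole-5-thiol, Sc1nnnn1-c1ccccc1
Why: SN2 displacement of the primary chloride by the soft tetrazolethiolate gives S-alkylation cleanly under conditions that leave the ketone and silyl ethers alone.

Step 17
Reactants: 26 (2S,8R)-2,8-bis[(tert-butyldimethylsilyl)oxy]-11-[(1-phenyl-1H-tetrazol-5-yl)sulfanyl]undecan-5-one
Product: 28 5-({3-[(2R,7S)-7-methyl-1,6-dioxaspiro[4.4]nonan-2-yl]propyl}sulfanyl)-1-phenyl-1H-tetrazole (ca. 1:1 pair of C5 epimers), via keto diol 27 (not isolated)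
Conditions: 48% aq HF, MeCN, 0 °C → rt
Reagents that add atoms: none
Why: Acidic desilylation releases the 1,7-dihydroxy-4-ketone, which undergoes thermodynamic spiroketalisation to close both tetrahydrofuran rings at once with retention at C2 and C7, the spiro carbon forming as a near 1:1 pair because the two epimers are almost equal in energy.

Step 18
Reactants: 28 5-({3-[(2R,7S)-7-methyl-1,6-dioxaspiro[4.4]nonan-2-yl]propyl}sulfanyl)-1-phenyl-1H-tetrazole (C5 epimer pair)
Product: 29 5-({3-[(2R,7S)-7-methyl-1,6-dioxaspiro[4.4]nonan-2-yl]propyl}sulfonyl)-1-phenyl-1H-tetrazole (C5 epimer pair)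
Conditions: (NH4)6Mo7O24·4H2O (10 mol %), 30% aq H2O2 (10 equiv), EtOH, 0 °C → rt
Reagents that add atoms: hydrogen peroxide, OO
Why: Molybdate-catalysed peroxide oxidation takes the sulfide through the sulfoxide to the sulfone, and the spiroketal tolerates these conditions.

Step 19
Reactants: 29 5-({3-[(2R,7S)-7-methyl-1,6-dioxaspiro[4.4]nonan-2-yl]propyl}sulfonyl)-1-phenyl-1H-tetrazole (C5 epimer pair); 11 (3S)-5,7-dimethoxy-3-(3-oxopropyl)isobenzofuran-1(3H)-one
Product: 31 (3S)-5,7-dimethoxy-3-{(3E)-6-[(2S,7S)-7-methyl-1,6-dioxaspiro[4.4]nonan-2-yl]hex-3-en-1-yl}isobenzofuran-1(3H)-one (E major; C5'' epimer pair), via potassium sulfonyl carbanion 30 (not isolated)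
Conditions: KN(SiMe3)2 (1.1 equiv), DME, −78 °C, 30 min; then 11, −78 °C → rt; sat. aq NH4Cl
Reagents that add atoms: none
Why: Julia–Kocienski olefination, in which the metalated tetrazolyl sulfone adds to the aldehyde much faster than to the lactone and Smiles rearrangement with loss of SO2 and the tetrazolone gives the alkene, whose geometry is erased in the next step.

Step 20
Reactants: 31 (3S)-5,7-dimethoxy-3-{(3E)-6-[(2S,7S)-7-methyl-1,6-dioxaspiro[4.4]nonan-2-yl]hex-3-en-1-yl}isobenzofuran-1(3H)-one (E major; C5'' epimer pair)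
Product: 32 (3S)-5,7-dimethoxy-3-{6-[(2S,7S)-7-methyl-1,6-dioxaspiro[4.4]nonan-2-yl]hexyl}isobenzofuran-1(3H)-one (C5'' epimer pair)
Conditions: H2 (1 atm), PtO2 (5 mol %), EtOAc, rt
Reagents that add atoms: none
Why: Catalytic hydrogenation saturates the disubstituted alkene, and PtO2 at 1 atm leaves the benzylic lactone C–O bond, the arene and the spiroketal intact.

Step 21
Reactants: 32 (3S)-5,7-dimethoxy-3-{6-[(2S,7S)-7-methyl-1,6-dioxaspiro[4.4]nonan-2-yl]hexyl}isobenzofuran-1(3H)-one (C5'' epimer pair)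
Product: 33 (3S)-5,7-dimethoxy-3-{6-[(2S,5S,7S)-7-methyl-1,6-dioxaspiro[4.4]nonan-2-yl]hexyl}isobenzofuran-1(3H)-one
Conditions: semi-preparative HPLC (silica, hexane/EtOAc); recovered 5''R epimer: CSA (10 mol %), CH2Cl2, rt, then HPLC again (3 cycles)
Reagents that add atoms: none
Why: Acid-catalysed spiroketal epimerisation (ring opening to the oxocarbenium ion and reclosure) interconverts only the two C5'' epimers, so removing the (5''S) epimer by HPLC and returning the (5''R) epimer to equilibration sets the spiro centre without touching C3, C2'' or C7''.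

## Compound list

1 | 3,5-dimethoxybenzoyl chloride | COc1cc(OC)cc(c1)C(Cl)=O | starting material
2 | N,3,5-trimethoxy-N-methylbenzamide | COc1cc(OC)cc(c1)C(=O)N(C)OC | intermediate
3 | [2-(1,3-dioxan-2-yl)ethyl]magnesium bromide | Br[Mg]CCC1OCCCO1 | starting material
4 | bromomagnesium alkoxide of the tetrahedral adduct of 2 and 3 | COc1cc(OC)cc(c1)C(O[Mg]Br)(CCC1OCCCO1)N(C)OC | intermediate (not isolated)
5 | 3-(1,3-dioxan-2-yl)-1-(3,5-dimethoxyphenyl)propan-1-one | COc1cc(OC)cc(c1)C(=O)CCC1OCCCO1 | intermediate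
6 | (1S)-3-(1,3-dioxan-2-yl)-1-(3,5-dimethoxyphenyl)propan-1-ol | COc1cc(OC)cc(c1)[C@H](CCC1OCCCO1)O | intermediate
7 | (1S)-1-(2-bromo-3,5-dimethoxyphenyl)-3-(1,3-dioxan-2-yl)propan-1-ol | COc1cc(OC)c(Br)c(c1)[C@H](CCC1OCCCO1)O | intermediate
8 | lithium (1S)-3-(1,3-dioxan-2-yl)-1-(2-lithio-3,5-dimethoxyphenyl)propan-1-olate | COc1cc(OC)c([Li])c(c1)[C@H](CCC1OCCCO1)O[Li] | intermediate (not isolated)
9 | 2-[(1S)-3-(1,3-dioxan-2-yl)-1-hydroxypropyl]-4,6-dimethoxybenzoic acid | COc1cc(OC)c(C(O)=O)c(c1)[C@H](CCC1OCCCO1)O | intermediate (not isolated)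
10 | (3S)-3-[2-(1,3-dioxan-2-yl)ethyl]-5,7-dimethoxyisobenzofuran-1(3H)-one | COc1cc(OC)c2c(c1)[C@H](CCC1OCCCO1)OC2=O | intermediate
11 | (3S)-5,7-dimethoxy-3-(3-oxopropyl)isobenzofuran-1(3H)-one | COc1cc(OC)c2c(c1)[C@H](CCC=O)OC2=O | intermediate
12 | ethyl levulinate | CCOC(=O)CCC(C)=O | starting material
13 | ethyl (4S)-4-hydroxypentanoate | CCOC(=O)CC[C@H](C)O | intermediate
14 | ethyl (4S)-4-[(tert-butyldimethylsilyl)oxy]pentanoate | CCOC(=O)CC[C@H](C)O[Si](C)(C)C(C)(C)C | intermediate
15 | (4S)-4-[(tert-butyldimethylsilyl)oxy]-N-methoxy-N-methylpentanamide | CON(C)C(=O)CC[C@H](C)O[Si](C)(C)C(C)(C)C | intermediate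
16 | 4-chlorobutanoyl chloride | ClCCCC(Cl)=O | starting material
17 | bis(trimethylsilyl)acetylene | C[Si](C)(C)C#C[Si](C)(C)C | starting material
18 | 6-chloro-1-(trimethylsilyl)hex-1-yn-3-one | ClCCCC(=O)C#C[Si](C)(C)C | intermediate
19 | (3S)-6-chloro-1-(trimethylsilyl)hex-1-yn-3-ol | ClCCC[C@H](O)C#C[Si](C)(C)C | intermediate
20 | tert-butyl{[(3S)-6-chloro-1-(trimethylsilyl)hex-1-yn-3-yl]oxy}dimethylsilane | ClCCC[C@H](O[Si](C)(C)C(C)(C)C)C#C[Si](C)(C)C | intermediate
21 | tert-butyl{[(3S)-6-chlorohex-1-yn-3-yl]oxy}dimethylsilane | ClCCC[C@H](O[Si](C)(C)C(C)(C)C)C#C | intermediate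
22 | lithium acetylide of 21 | ClCCC[C@H](O[Si](C)(C)C(C)(C)C)C#C[Li] | intermediate (not isolated)
23 | lithium alkoxide of the tetrahedral adduct of 22 and 15 | C[C@H](O[Si](C)(C)C(C)(C)C)CCC(O[Li])(N(C)OC)C#C[C@@H](O[Si](C)(C)C(C)(C)C)CCCCl | intermediate (not isolated)
24 | (2S,8S)-2,8-bis[(tert-butyldimethylsilyl)oxy]-11-chloroundec-6-yn-5-one | C[C@H](O[Si](C)(C)C(C)(C)C)CCC(=O)C#C[C@@H](O[Si](C)(C)C(C)(C)C)CCCCl | intermediate
25 | (2S,8R)-2,8-bis[(tert-butyldimethylsilyl)oxy]-11-chloroundecan-5-one | C[C@H](O[Si](C)(C)C(C)(C)C)CCC(=O)CC[C@@H](O[Si](C)(C)C(C)(C)C)CCCCl | intermediate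
26 | (2S,8R)-2,8-bis[(tert-butyldimethylsilyl)oxy]-11-[(1-phenyl-1H-tetrazol-5-yl)sulfanyl]undecan-5-one | C[C@H](O[Si](C)(C)C(C)(C)C)CCC(=O)CC[C@@H](O[Si](C)(C)C(C)(C)C)CCCSc1nnnn1-c1ccccc1 | intermediate
27 | (2S,8R)-2,8-dihydroxy-11-[(1-phenyl-1H-tetrazol-5-yl)sulfanyl]undecan-5-one | C[C@H](O)CCC(=O)CC[C@@H](O)CCCSc1nnnn1-c1ccccc1 | intermediate (not isolated)
28 | 5-({3-[(2R,7S)-7-methyl-1,6-dioxaspiro[4.4]nonan-2-yl]propyl}sulfanyl)-1-phenyl-1H-tetrazole, ca. 1:1 pair of C5 epimers (spiro atom left open) | c1ccccc1-n1nnnc1SCCC[C@H]1CCC2(CC[C@H](C)O2)O1 | intermediate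
29 | 5-({3-[(2R,7S)-7-methyl-1,6-dioxaspiro[4.4]nonan-2-yl]propyl}sulfonyl)-1-phenyl-1H-tetrazole, C5 epimer pair | c1ccccc1-n1nnnc1S(=O)(=O)CCC[C@H]1CCC2(CC[C@H](C)O2)O1 | intermediate
30 | potassium salt of the α-sulfonyl carbanion of 29 | c1ccccc1-n1nnnc1S(=O)(=O)[CH-]CC[C@H]1CCC2(CC[C@H](C)O2)O1.[K+] | intermediate (not isolated)
31 | (3S)-5,7-dimethoxy-3-{(3E)-6-[(2S,7S)-7-methyl-1,6-dioxaspiro[4.4]nonan-2-yl]hex-3-en-1-yl}isobenzofuran-1(3H)-one, E major, C5'' epimer pair | COc1cc(OC)c2c(c1)[C@H](CC/C=C/CC[C@H]1CCC3(CC[C@H](C)O3)O1)OC2=O | intermediate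
32 | (3S)-5,7-dimethoxy-3-{6-[(2S,7S)-7-methyl-1,6-dioxaspiro[4.4]nonan-2-yl]hexyl}isobenzofuran-1(3H)-one, C5'' epimer pair | COc1cc(OC)c2c(c1)[C@H](CCCCCC[C@H]1CCC3(CC[C@H](C)O3)O1)OC2=O | intermediate
33 | (3S)-5,7-dimethoxy-3-{6-[(2S,5S,7S)-7-methyl-1,6-dioxaspiro[4.4]nonan-2-yl]hexyl}isobenzofuran-1(3H)-one | COc1cc(OC)c2c(c1)[C@H](CCCCCC[C@H]1CC[C@]3(CC[C@H](C)O3)O1)OC2=O | target

## Summary

Total step count: 21. Longest linear sequence: 12 steps (steps 10 to 21, from 16 and 17).

Three steps most likely to fail: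

Step 21. The two spiro epimers may separate poorly or recycle slowly on scale. The fallback sets out from 25 and comes back to the route at 33. Chloro ketone 25 is desilylated and cyclised (48% aq HF, MeCN) to (2R,7S)-2-(3-chloropropyl)-7-methyl-1,6-dioxaspiro[4.4]nonane as its C5 epimer pair F1. The epimers of this small, volatile spiroketal are separated by preparative GC or careful flash chromatography (pentane/Et2O), with the unwanted epimer re-equilibrated by CSA and re-separated, to give (2R,5S,7S)-2-(3-chloropropyl)-7-methyl-1,6-dioxaspiro[4.4]nonane F2. All later operations are kept free of acid: thiolate displacement (1-phenyl-1H-tetrazole-5-thiol, K2CO3, DMF) gives 5-({3-[(2R,5S,7S)-7-methyl-1,6-dioxaspiro[4.4]nonan-2-yl]propyl}sulfanyl)-1-phenyl-1H-tetrazole F3; buffered oxidation (mCPBA, NaHCO3, CH2Cl2) gives the corresponding sulfone F4; Julia–Kocienski olefination with 11 (KN(SiMe3)2, DME) gives the single-epimer alkene (3S)-5,7-dimethoxy-3-{(3E)-6-[(2S,5S,7S)-7-methyl-1,6-dioxaspiro[4.4]nonan-2-yl]hex-3-en-1-yl}isobenzofuran-1(3H)-one F5; hydrogenation over PtO2 in EtOAc containing a trace of K2CO3 then gives 33 directly.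

Step 19. The metalated sulfone may enolise aldehyde 11 or attack the lactone. The fallback sets out from 25 and comes back to the route at 32, replacing the sulfone olefination by a Wittig reaction. Chloro ketone 25 is cyclised as above to the chloro spiroketal pair F1, exchanged with NaI in acetone at reflux to (2R,7S)-2-(3-iodopropyl)-7-methyl-1,6-dioxaspiro[4.4]nonane F6 (C5 epimer pair), and heated with PPh3 in MeCN to {3-[(2R,7S)-7-methyl-1,6-dioxaspiro[4.4]nonan-2-yl]propyl}triphenylphosphonium iodide F7. The non-stabilised ylide (NaN(SiMe3)2, THF, −78 °C) reacts with 11 selectively at the aldehyde to give (3S)-5,7-dimethoxy-3-{(3Z)-6-[(2S,7S)-7-methyl-1,6-dioxaspiro[4.4]nonan-2-yl]hex-3-en-1-yl}isobenzofuran-1(3H)-one F8, which is hydrogenated (H2, PtO2, EtOAc) to 32.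

Step 5. The hindered dilithiated species may be protonated or butylated before it captures CO2. The fallback sets out from 7 and comes back to the route at 10 by palladium-catalysed carbonylative lactonisation: CO (1 atm), Pd(OAc)2 (3 mol %), Xantphos (6 mol %), Et3N, toluene, 90 °C. Oxidative addition of zerovalent palladium into the C–Br bond, CO insertion and intramolecular capture of the acyl palladium species by the benzylic hydroxyl give 10 without any organolithium and without touching the stereocentre; it makes no new compound (entry F0).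

Further compounds
F1 | step 21 | (2R,7S)-2-(3-chloropropyl)-7-methyl-1,6-dioxaspiro[4.4]nonane, C5 epimer pair | ClCCC[C@H]1CCC2(CC[C@H](C)O2)O1
F2 | step 21 | (2R,5S,7S)-2-(3-chloropropyl)-7-methyl-1,6-dioxaspiro[4.4]nonane | ClCCC[C@H]1CC[C@]2(CC[C@H](C)O2)O1
F3 | step 21 | 5-({3-[(2R,5S,7S)-7-methyl-1,6-dioxaspiro[4.4]nonan-2-yl]propyl}sulfanyl)-1-phenyl-1H-tetrazole | c1ccccc1-n1nnnc1SCCC[C@H]1CC[C@]2(CC[C@H](C)O2)O1
F4 | step 21 | 5-({3-[(2R,5S,7S)-7-methyl-1,6-dioxaspiro[4.4]nonan-2-yl]propyl}sulfonyl)-1-phenyl-1H-tetrazole | c1ccccc1-n1nnnc1S(=O)(=O)CCC[C@H]1CC[C@]2(CC[C@H](C)O2)O1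
F5 | step 21 | (3S)-5,7-dimethoxy-3-{(3E)-6-[(2S,5S,7S)-7-methyl-1,6-dioxaspiro[4.4]nonan-2-yl]hex-3-en-1-yl}isobenzofuran-1(3H)-one | COc1cc(OC)c2c(c1)[C@H](CC/C=C/CC[C@H]1CC[C@]3(CC[C@H](C)O3)O1)OC2=O
F6 | step 19 | (2R,7S)-2-(3-iodopropyl)-7-methyl-1,6-dioxaspiro[4.4]nonane, C5 epimer pair | ICCC[C@H]1CCC2(CC[C@H](C)O2)O1
F7 | step 19 | {3-[(2R,7S)-7-methyl-1,6-dioxaspiro[4.4]nonan-2-yl]propyl}triphenylphosphonium iodide, C5 epimer pair | [I-].c1ccccc1[P+](c1ccccc1)(c1ccccc1)CCC[C@H]1CCC2(CC[C@H](C)O2)O1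
F8 | step 19 | (3S)-5,7-dimethoxy-3-{(3Z)-6-[(2S,7S)-7-methyl-1,6-dioxaspiro[4.4]nonan-2-yl]hex-3-en-1-yl}isobenzofuran-1(3H)-one, C5'' epimer pair | COc1cc(OC)c2c(c1)[C@H](CC/C=C\CC[C@H]1CCC3(CC[C@H](C)O3)O1)OC2=O
F0 | step 5 | none | none
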